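The route takes the cyclobutane (C4–C5–C11–C10) apart at both bonds to C5. C4 is the γ-carbon and C11 the α′-carbon of the ring A enone (C1=O, C2=C3), so C5 can enter as an aldehyde and lose its oxygen later. The key step is an intramolecular vinylogous Mukaiyama aldol reaction. In one operation it joins C4 to C5, closes the seven-membered ring (C4–C10) cis on ring A, sets C4 and C5, and restores the enone. Its precursor is the linear silyl dienol ether of a C10-quaternary 3-methylcyclohexenone whose C9–C6 chain ends in the non-enolisable C5 aldehyde. That dienol ether comes regiospecifically from a Birch-derived β,γ-enone.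

Key step: step 12

Numbering (longipinane type, used for every compound): C1 ketone; C2=C3 alkene with methyl on C3; C4 and C11 bridgeheads; C5 cyclobutane CH; C6 CMe2; C7 senecioate carbon; C8 CH2; C9 isovalerate carbon; C10 quaternary carbon with methyl. The target is 4R,5S,7R,9R,10R,11R, and O7/O9 are 1,3-anti.
Remark 1: Birch methylation gives C10 as a racemate and no later reagent can correct it, so the acid is resolved. Which antipode of the amine gives the less soluble salt with the (R)-acid must be found by trial; the route is written for that antipode.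
Remark 2: (−)-Ipc2BCl is assumed to be the antipode that attacks the Re face of aldehyde 12 and gives 7R. Both antipodes are commercial.
Remark 3: the C10 descriptor switches between R and S along the route only because CIP priorities change. The geometry stays the same.

Step 1
Reactants: 1 3-methoxy-5-methylbenzoic acid; 2 iodomethane
Product: 4 (±)-3-methoxy-1,5-dimethylcyclohexa-2,5-diene-1-carboxylic acid, via dilithium dienediolate 3 (not isolated)
Conditions: Li (3.3 equiv), NH3(l)/THF, −78 °C; MeI, −78 → −33 °C; NH4Cl; cold aq. NaH2PO4 to pH 5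
Reagents that add atoms: iodomethane CI
Why: Birch reductive alkylation, in which the carboxylate directs reduction to C10 and C2, the methoxy and methyl groups stay on the two surviving double bonds, and dienediolate 3 is methylated at C10 to give the quaternary centre as a racemate.

Step 2
Reactants: 4 racemic acid; 5 1-phenylethylamine
Product: 6 1-phenylethylammonium (1R)-3-methoxy-1,5-dimethylcyclohexa-2,5-diene-1-carboxylate
Conditions: PhCH(Me)NH2 (1.0 equiv, enantiomer chosen to crystallise the 10R acid), EtOAc, recrystallise to constant rotation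
Reagents that add atoms: 1-phenylethylamine CC(N)c1ccccc1
Why: Classical resolution through diastereomeric salts, in which the less soluble salt is purified by recrystallisation and its configuration secured by X-ray analysis, fixing C10 as R.

Step 3
Reactants: 6 resolved salt; 7 methyllithium
Product: 9 1-[(1R)-3-methoxy-1,5-dimethylcyclohexa-2,5-dien-1-yl]ethan-1-one, via free (R)-acid 8 (not isolated)
Conditions: cold 10% aq. citric acid/Et2O, dry; MeLi (2.2 equiv), Et2O, 0 → 23 °C; pour into cold aq. NH4Cl
Reagents that add atoms: methyllithium [Li]C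
Why: Ketone synthesis from a lithium carboxylate and an alkyllithium, in which the dilithio gem-diolate lasts until the quench, the quaternary C10 blocks over-addition and cannot epimerise, and the basic medium spares the enol ether.

Step 4
Reactants: 10 2,2-dimethylpropane-1,3-diol
Product: 11 2,2-dimethyl-3-(triethylsilyloxy)propan-1-ol
Conditions: NaH (1.0 equiv), THF, 23 °C; Et3SiCl (1.0 equiv)
Reagents that add atoms: chlorotriethylsilane CC[Si](Cl)(CC)CC
Why: Monosilylation of a symmetrical diol through its sparingly soluble monosodium alkoxide, which limits O-silylation to one hydroxyl group.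

Step 5
Reactants: 11 mono-TES ether
Product: 12 2,2-dimethyl-3-(triethylsilyloxy)propanal
Conditions: Dess–Martin periodinane, NaHCO3, CH2Cl2, 0 → 23 °C
Reagents that add atoms: none
Why: Buffered Dess–Martin oxidation of a neopentyl primary alcohol, which keeps the TES ether and gives an aldehyde with no α-hydrogen.

Step 6
Reactants: 9 methyl ketone; 12 aldehyde
Product: 14 (3R)-3-hydroxy-1-[(1R)-3-methoxy-1,5-dimethylcyclohexa-2,5-dien-1-yl]-4,4-dimethyl-5-(triethylsilyloxy)pentan-1-one, via diisopinocampheylboron enolate 13 (not isolated)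
Conditions: (−)-Ipc2BCl, Et3N, Et2O, 0 °C; 12, −78 → −20 °C; H2O2, MeOH, pH 7 buffer, 0 °C
Reagents that add atoms: none
Why: Reagent-controlled boron aldol reaction in which only the C8 methyl of 9 can be enolised, the isopinocampheyl ligands of 13 choose the Re face of 12 in the cyclic transition state (7R), and the minor C7 epimer is a diastereomer removable by chromatography because C10 is already fixed.

Step 7
Reactants: 14 β-hydroxy ketone; 15 benzaldehyde
Product: 16 (1R,3R)-1-hydroxy-1-[(1R)-3-methoxy-1,5-dimethylcyclohexa-2,5-dien-1-yl]-4,4-dimethyl-5-(triethylsilyloxy)pentan-3-yl benzoate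
Conditions: SmI2 (0.3 equiv), PhCHO (5 equiv), THF, −10 °C; Et3N-deactivated silica
Reagents that add atoms: benzaldehyde O=Cc1ccccc1
Why: Evans–Tishchenko reduction, in which the hemiacetal of O7 with benzaldehyde, held on trivalent samarium together with the C9 ketone, delivers hydride intramolecularly to give the 1,3-anti (9R) alcohol and, in the same step, distinguishes the two oxygens by leaving a non-enolisable benzoate on O7.

Step 8
Reactants: 16 hydroxy benzoate
Product: 17 the C9 tert-butyldimethylsilyl ether of 16 (7R,9R,10R)
Conditions: TBSOTf, 2,6-lutidine, CH2Cl2, −78 → 0 °C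
Reagents that add atoms: tert-butyldimethylsilyl triflate CC(C)(C)[Si](C)(C)OS(=O)(=O)C(F)(F)F
Why: O-silylation with a silyl triflate, reactive enough for the neopentyl C9 carbinol, places at O9 an ether that the later C11 enolate cannot acylate itself with.

Step 9
Reactants: 17 fully protected diene
Product: 18 (7R,9R,10S)-β,γ-enone alcohol: C1 ketone, C3=C4 alkene, free C5 hydroxyl, O7 benzoate, O9 TBS ether
Conditions: AcOH/THF/H2O (3:1:1), 23 °C
Reagents that add atoms: water O
Why: Mild acid hydrolysis of a Birch enol ether, which stops at the unconjugated C3=C4 ketone because the acid is too weak to move the double bond, while the same medium cleaves the primary TES ether and leaves the hindered secondary TBS ether and the benzoate.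

Step 10
Reactants: 18 keto alcohol
Product: 19 (7R,9R,10S)-keto aldehyde: C5 aldehyde, C1 ketone, C3=C4 alkene
Conditions: Dess–Martin periodinane, NaHCO3, CH2Cl2, 0 °C
Reagents that add atoms: none
Why: Buffered Dess–Martin oxidation, neutral enough to leave the β,γ-enone unconjugated and fast enough to forestall benzoyl migration from O7 to O5.

Step 11
Reactants: 19 keto aldehyde
Product: 20 (7R,9R,10S)-silyl dienol ether: C1(OTBS)=C2–C3(Me)=C4 in ring A, with the chain C9(OTBS)–C8–C7(OBz)–C6Me2–C5HO on C10
Conditions: TBSOTf (1.2 equiv), Et3N (3 equiv), CH2Cl2, −78 °C; cold aq. NaHCO3; Et3N-deactivated silica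
Reagents that add atoms: tert-butyldimethylsilyl triflate CC(C)(C)[Si](C)(C)OS(=O)(=O)C(F)(F)F
Why: Soft enolisation and O-silylation, in which the C2 hydrogens (α to C1=O and allylic to C3=C4) are removed far faster than the neopentyl C11 hydrogens, so only the linear dienol ether forms, and the aldehyde has nothing to enolise.

Step 12
Reactants: 20 silyl dienol ether aldehyde
Product: 21 (4R,5S,7R,9R,10S)-cis-fused bicyclo[5.4.0]undec-2-en-1-one: C5 hydroxyl, O7 benzoate, O9 TBS ether, methyls on C3, C6 (two) and C10
Conditions: BF3·OEt2 (1.5 equiv), 2,6-di-tert-butylpyridine, CH2Cl2 (0.005 M), −78 → −40 °C; aq. NaHCO3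
Reagents that add atoms: none
Why: BF3 binds the C5 aldehyde, C4 (the γ terminus of the C1(OSi)=C2–C3=C4 unit) attacks it, and the resulting silyloxyallyl cation loses its silyl group as the fluoride, which returns the C1 ketone and the C2=C3 double bond. The closest known reaction type is the intramolecular vinylogous Mukaiyama aldol reaction of cyclic silyl dienol ethers, common for five- and six-membered rings and rarer for seven. The seven-membered ring (C4–C5–C6–C7–C8–C9–C10) closes in the 7-(enolexo)-exo-trig mode, helped by the two quaternary carbons C6 and C10 in the tether. C4 is controlled by the tether: the chain hangs from C10 and reaches only the diene face syn to C9, so C5 and C9 end up cis on ring A (H4 cis to the C10 methyl). C5 is controlled by the open, staggered transition state, in which C6 takes the sector between C10 and H4 and the BF3-bound oxygen the sector anti to C10, leaving the aldehyde hydrogen between C10 and C3 and giving the (5S)-carbinol whose C–O bond later points away from C11. The step needs γ- over α-attack and an intact aldehyde: C2 cannot span the tether, the dienol ether regiochemistry was fixed in step 11, C6 carries no hydrogen, and high dilution with a hindered pyridine suppresses intermolecular aldol reaction and protodesilylation.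

Step 13
Reactants: 21 bicyclic hydroxy enone
Product: 22 the C5 methanesulfonate of 21 (4R,5S,7R,9R,10S)
Conditions: MsCl, Et3N, CH2Cl2, −20 °C
Reagents that add atoms: methanesulfonyl chloride CS(Cl)(=O)=O
Why: Mesylation through sulfene, which reaches hindered secondary alcohols, retains the C5 configuration, and is run cold so that the amine does not start loss of the sulfonate.

Step 14
Reactants: 22 mesylate
Product: 24 (4R,5S,7R,9R,10R,11R)-7-benzoyloxy-9-(tert-butyldimethylsilyloxy)longipin-2-en-1-one, via potassium C11 enolate 23 (not isolated)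
Conditions: KN(SiMe3)2 (1.1 equiv), THF, −78 °C; DMPU, −78 → 23 °C
Reagents that add atoms: none
Why: Intramolecular enolate alkylation (4-exo-tet), an established entry to bicyclo[3.1.1]heptanones from keto sulfonates, in which kinetic α′-deprotonation gives cross-conjugated enolate 23, the pseudo-axial C5 lies over C11 with its C–O bond pointing away so that substitution with inversion forms C5–C11 and sets C5 and C11, and H4 lies in the nodal plane of the π system in this conformer, which holds back elimination.

Step 15
Reactants: 24 tricyclic benzoate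
Product: 25 (4R,5S,7R,9R,10R,11R)-7-hydroxy-9-(tert-butyldimethylsilyloxy)longipin-2-en-1-one
Conditions: K2CO3, MeOH, 40 °C
Reagents that add atoms: none
Why: Base-catalysed transesterification (methanolysis) of the benzoate, harmless to the TBS ether and to an enone whose α′ and γ ring positions are bridgeheads.

Step 16
Reactants: 25 C7 alcohol; 26 3-methylbut-2-enoyl chloride
Product: 27 (4R,5S,7R,9R,10R,11R)-9-(tert-butyldimethylsilyloxy)-7-(3-methylbut-2-enoyloxy)longipin-2-en-1-one
Conditions: Me2C=CHCOCl, pyridine, DMAP (cat.), CH2Cl2, 0 → 40 °C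
Reagents that add atoms: 3-methylbut-2-enoyl chloride CC(C)=CC(Cl)=O
Why: DMAP-catalysed acylation of a neopentyl secondary alcohol with pyridine as the only base, so that vinylketene formation and the resulting deconjugation of the senecioate are avoided.

Step 17
Reactants: 27 silyl ether
Product: 28 (4R,5S,7R,9R,10R,11R)-9-hydroxy-7-(3-methylbut-2-enoyloxy)longipin-2-en-1-one
Conditions: HF·pyridine, THF, 0 → 23 °C
Reagents that add atoms: none
Why: Fluoride-mediated desilylation under mildly acidic conditions, which generates no alkoxide, so the senecioate stays on O7 (O7 and O9 are also far apart in the tricycle).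

Step 18
Reactants: 28 C9 alcohol; 29 3-methylbutanoyl chloride
Product: 30 CNP0214473.1, (4R,5S,7R,9R,10R,11R)-9-(3-methylbutanoyloxy)-7-(3-methylbut-2-enoyloxy)longipin-2-en-1-one
Conditions: Me2CHCH2COCl, pyridine, DMAP (cat.), CH2Cl2, 23 → 40 °C
Reagents that add atoms: 3-methylbutanoyl chloride CC(C)CC(Cl)=O
Why: DMAP-catalysed acylation of the last free hydroxyl group, which touches no stereocentre and completes the target.

Compound list
1 | 3-methoxy-5-methylbenzoic acid | COc1cc(C)cc(c1)C(O)=O | starting material
2 | iodomethane | CI | starting material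
3 | dilithium dienediolate from Birch reduction of 1 | [Li+].[Li+].[O-]C([O-])=C1C=C(OC)CC(C)=C1 | intermediate
4 | (±)-3-methoxy-1,5-dimethylcyclohexa-2,5-diene-1-carboxylic acid | COC1=CC(C)(C(O)=O)C=C(C)C1 | intermediate
5 | 1-phenylethylamine (one enantiomer; hand of the amine not drawn here, in salt 6 or in step 2) | CC(N)c1ccccc1 | starting material
6 | 1-phenylethylammonium (1R)-3-methoxy-1,5-dimethylcyclohexa-2,5-diene-1-carboxylate | CC([NH3+])c1ccccc1.[O-]C(=O)[C@@]1(C)C=C(OC)CC(C)=C1 | intermediate
7 | methyllithium | [Li]C | starting material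
8 | (1R)-3-methoxy-1,5-dimethylcyclohexa-2,5-diene-1-carboxylic acid | OC(=O)[C@@]1(C)C=C(OC)CC(C)=C1 | intermediate
9 | 1-[(1R)-3-methoxy-1,5-dimethylcyclohexa-2,5-dien-1-yl]ethan-1-one | CC(=O)[C@@]1(C)C=C(OC)CC(C)=C1 | intermediate
10 | 2,2-dimethylpropane-1,3-diol | OCC(C)(C)CO | starting material
11 | 2,2-dimethyl-3-(triethylsilyloxy)propan-1-ol | CC[Si](CC)(CC)OCC(C)(C)CO | intermediate
12 | 2,2-dimethyl-3-(triethylsilyloxy)propanal | CC[Si](CC)(CC)OCC(C)(C)C=O | intermediate
13 | diisopinocampheylboron enolate of 9 | C=C(OB([C@@H]1C[C@@H]2C[C@H]([C@H]1C)C2(C)C)[C@@H]1C[C@@H]2C[C@H]([C@H]1C)C2(C)C)[C@@]1(C)C=C(OC)CC(C)=C1 | intermediate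
14 | (7R,10R)-β-hydroxy ketone | CC[Si](CC)(CC)OCC(C)(C)[C@H](O)CC(=O)[C@@]1(C)C=C(OC)CC(C)=C1 | intermediate
15 | benzaldehyde | O=Cc1ccccc1 | starting material
16 | (7R,9R,10R)-anti diol O7-monobenzoate | CC[Si](CC)(CC)OCC(C)(C)[C@H](OC(=O)c1ccccc1)C[C@@H](O)[C@@]1(C)C=C(OC)CC(C)=C1 | intermediate
17 | (7R,9R,10R)-O9-TBS ether of 16 | CC[Si](CC)(CC)OCC(C)(C)[C@H](OC(=O)c1ccccc1)C[C@@H](O[Si](C)(C)C(C)(C)C)[C@@]1(C)C=C(OC)CC(C)=C1 | intermediate
18 | (7R,9R,10S)-β,γ-enone C5 alcohol | OCC(C)(C)[C@H](OC(=O)c1ccccc1)C[C@@H](O[Si](C)(C)C(C)(C)C)[C@@]1(C)CC(=O)CC(C)=C1 | intermediate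
19 | (7R,9R,10S)-β,γ-enone C5 aldehyde | O=CC(C)(C)[C@H](OC(=O)c1ccccc1)C[C@@H](O[Si](C)(C)C(C)(C)C)[C@@]1(C)CC(=O)CC(C)=C1 | intermediate
20 | (7R,9R,10S)-linear silyl dienol ether aldehyde (key-step precursor) | O=CC(C)(C)[C@H](OC(=O)c1ccccc1)C[C@@H](O[Si](C)(C)C(C)(C)C)[C@@]1(C)CC(O[Si](C)(C)C(C)(C)C)=CC(C)=C1 | intermediate
21 | (4R,5S,7R,9R,10S)-cis-fused bicyclic enone C5 alcohol (key-step product) | O=C(O[C@@H]1C[C@@H](O[Si](C)(C)C(C)(C)C)[C@@]2(C)CC(=O)C=C(C)[C@H]2[C@H](O)C1(C)C)c1ccccc1 | intermediate
22 | C5 mesylate of 21 | O=C(O[C@@H]1C[C@@H](O[Si](C)(C)C(C)(C)C)[C@@]2(C)CC(=O)C=C(C)[C@H]2[C@H](OS(C)(=O)=O)C1(C)C)c1ccccc1 | intermediate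
23 | potassium C11 (cross-conjugated) enolate of 22 | O=C(O[C@@H]1C[C@@H](O[Si](C)(C)C(C)(C)C)[C@@]2(C)C=C([O-])C=C(C)[C@H]2[C@H](OS(C)(=O)=O)C1(C)C)c1ccccc1.[K+] | intermediate
24 | 7-benzoyloxy-9-(tert-butyldimethylsilyloxy)longipin-2-en-1-one | O=C(O[C@@H]1C[C@@H](O[Si](C)(C)C(C)(C)C)[C@@]2(C)[C@@H]3C(=O)C=C(C)[C@H]2[C@@H]3C1(C)C)c1ccccc1 | intermediate
25 | 7-hydroxy-9-(tert-butyldimethylsilyloxy)longipin-2-en-1-one | O[C@@H]1C[C@@H](O[Si](C)(C)C(C)(C)C)[C@@]2(C)[C@@H]3C(=O)C=C(C)[C@H]2[C@@H]3C1(C)C | intermediate
26 | 3-methylbut-2-enoyl chloride | CC(C)=CC(Cl)=O | starting material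
27 | 9-(tert-butyldimethylsilyloxy)-7-(3-methylbut-2-enoyloxy)longipin-2-en-1-one | CC(C)=CC(=O)O[C@@H]1C[C@@H](O[Si](C)(C)C(C)(C)C)[C@@]2(C)[C@@H]3C(=O)C=C(C)[C@H]2[C@@H]3C1(C)C | intermediate
28 | 9-hydroxy-7-(3-methylbut-2-enoyloxy)longipin-2-en-1-one | CC(C)=CC(=O)O[C@@H]1C[C@@H](O)[C@@]2(C)[C@@H]3C(=O)C=C(C)[C@H]2[C@@H]3C1(C)C | intermediate
29 | 3-methylbutanoyl chloride | CC(C)CC(Cl)=O | starting material
30 | CNP0214473.1 | CC(C)=CC(=O)O[C@@H]1C[C@@H](OC(=O)CC(C)C)[C@@]2(C)[C@@H]3C(=O)C=C(C)[C@H]2[C@@H]3C1(C)C | target

Total step count: 18. Longest linear sequence: 16 (steps 1–3 and 6–18); steps 4 and 5 are a two-step side branch.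

Steps most likely to fail

Step 12. Bond formation between C4 and C5, each next to a quaternary carbon, may be slow enough that protodesilylation of the dienol ether or intermolecular aldol reaction takes over. Facial selectivity at the aldehyde may also be poor. The fallback sets out from keto aldehyde 19 and returns at 21. The silyl group is given up, and the C3=C4 double bond of the β,γ-enone itself acts as the nucleophile in a Me2AlCl-promoted intramolecular carbonyl–ene cyclisation (CH2Cl2, −78 → 0 °C, high dilution). Hydrogen transfer from C2 gives 21 directly. Transfer from the C3 methyl gives the exocyclic-methylene hydroxy ketone F1, which a catalytic amount of DBU in CH2Cl2 brings into conjugation, so both channels end in 21.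

Step 14. Proton transfer from the C11 enolate to the extended dienolate, followed by loss of the sulfonate across C4–C5, may outrun the slow substitution at the hindered C5. The fallback sets out from mesylate 22 and returns at 24, and it removes the acidity of H4 before ring closure.
- Hydrogenation of C2=C3 (H2, Pd/C, EtOAc) gives the saturated keto mesylate F2; its C3 epimers are of no consequence.
- KOt-Bu in t-BuOH/THF equilibrates the two enolates. Only the C11 enolate can reach the back side of C5, and it closes to the saturated tricyclic ketone F3.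
- IBX in DMSO at 70 °C dehydrogenates C2–C3, the only position open because C11 is a bridgehead, and gives 24.

Step 2. The two enantiomers differ only by exchange of a methoxy and a methyl group on the ring, so the diastereomeric salts may co-crystallise and enrichment may stall. The fallback sets out from racemic acid 4 and returns at 9. MeLi under the conditions of step 3 converts 4 into the racemic methyl ketone F4. F4 is separated by preparative supercritical-fluid chromatography on a polysaccharide-type chiral stationary phase. The (R)-enantiomer is 9, and its configuration is secured by X-ray analysis of a crystalline later intermediate.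

Further compounds
F1 | step 12 | (4R,5S,7R,9R,10S)-3-methylidene isomer of 21 (C1 ketone unconjugated) | O=C(O[C@@H]1C[C@@H](O[Si](C)(C)C(C)(C)C)[C@@]2(C)CC(=O)CC(=C)[C@H]2[C@H](O)C1(C)C)c1ccccc1
F2 | step 14 | 2,3-dihydro derivative of mesylate 22 (C3 epimers) | O=C(O[C@@H]1C[C@@H](O[Si](C)(C)C(C)(C)C)[C@@]2(C)CC(=O)CC(C)[C@H]2[C@H](OS(C)(=O)=O)C1(C)C)c1ccccc1
F3 | step 14 | 2,3-dihydro derivative of 24 (saturated tricyclic ketone, C3 epimers) | O=C(O[C@@H]1C[C@@H](O[Si](C)(C)C(C)(C)C)[C@@]2(C)[C@@H]3C(=O)CC(C)[C@H]2[C@@H]3C1(C)C)c1ccccc1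
F4 | step 2 | (±)-1-(3-methoxy-1,5-dimethylcyclohexa-2,5-dien-1-yl)ethan-1-one | CC(=O)C1(C)C=C(OC)CC(C)=C1
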